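Everything rests on disconnecting ring A at C7–C8. Ring C is made first as an enantiopure (2S)-2-aryl-2,3-dihydropyran-4-one and ring A is folded onto it. The key step exploits that C5, C7 and C8a of ring A all carry oxygen, the pattern of a 1,3,5-tricarbonyl chain, and that O1 of ring C is already bound to C8a: a base-mediated Dieckmann closure of C8 onto the ester carbon C7 builds and aromatises ring A in one operation, with the 6-methoxy and 8-prenyl groups in place and no choice between two ortho oxygens. Its precursor is a dihydropyranone bearing a methoxymalonyl (β-keto ester) group at pyranone position 5 and a 4-methylpent-3-enyl chain at position 6.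

Key step: step 10

Remark: C2 to C8a are flavanone numbers throughout; C8 is the first carbon of the pyranone 6-side chain, C7 the ester carbon, and target, precursor and key-step product are all (2S).
Remark: the most acidic C–H of the precursor is C6–H between ketone and ester, not C8–H; the base in step 10 is chosen for that situation.
Remark: the facial sense in step 4 is assigned by analogy with aromatic aldehydes and is to be confirmed on 7 (Mosher esters); the (R)-ligand would be used if it proved opposite.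

Step 1
Reactants: 1 4-hydroxybenzaldehyde
Product: 2 4-(triisopropylsilyloxy)benzaldehyde
Conditions: iPr3SiCl, imidazole, DMF, rt
Reagents that add atoms: triisopropylsilyl chloride, CC(C)[Si](Cl)(C(C)C)C(C)C
Why: Imidazole-promoted silylation of the phenol gives a bulky aryl silyl ether that should survive the Lewis acid, mild acid and amine base of the later steps and can be removed at the end by buffered fluoride.

Step 2
Reactants: 3 tert-butyl acetoacetate
Product: 4 tert-butyl 3-(trimethylsilyloxy)but-2-enoate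
Conditions: TMSCl, Et3N, hexane, rt
Reagents that add atoms: chlorotrimethylsilane, C[Si](C)(C)Cl
Why: O-silylation of the enol of a β-keto ester under amine base (silyl enol ether formation).

Step 3
Reactants: 4 tert-butyl 3-(trimethylsilyloxy)but-2-enoate
Product: 5 1-tert-butoxy-1,3-bis(trimethylsilyloxy)buta-1,3-diene
Conditions: LiN(iPr)2, THF, −78 °C; TMSCl, −78 °C to 0 °C
Reagents that add atoms: chlorotrimethylsilane, C[Si](C)(C)Cl
Why: Kinetic γ-deprotonation and O-silylation give the Chan-type bis-silyl dienolate, and the tert-butyl ester excludes the Ireland–Claisen rearrangement that an allyl ester would undergo.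

Step 4
Reactants: 2 4-(triisopropylsilyloxy)benzaldehyde; 5 1-tert-butoxy-1,3-bis(trimethylsilyloxy)buta-1,3-diene
Product: 7 tert-butyl (5S)-5-hydroxy-3-oxo-5-[4-(triisopropylsilyloxy)phenyl]pentanoate, via bis-silylated aldol adduct 6 (not isolated)
Conditions: Ti(OiPr)4 (8 mol%), (S)-BINOL (8 mol%), 4 Å molecular sieves, THF, −78 °C to rt; then 1 M HCl, THF, 0 °C
Reagents that add atoms: none
Why: Vinylogous Mukaiyama aldol in which the dienolate reacts only at its terminal carbon and the (S)-BINOL–titanium complex is expected to direct it to the Si face of the bound aldehyde, which sets the (S)-carbinol.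

Step 5
Reactants: 8 5-methylhex-4-enoic acid
Product: 9 5-methylhex-4-enoyl chloride
Conditions: (COCl)2, DMF (cat.), CH2Cl2, 0 °C to rt
Reagents that add atoms: oxalyl chloride, O=C(Cl)C(Cl)=O
Why: Acid chloride formation through the chloroiminium catalyst at low temperature, where HCl should not add to the trisubstituted alkene.

Step 6
Reactants: 7 tert-butyl (5S)-5-hydroxy-3-oxo-5-[4-(triisopropylsilyloxy)phenyl]pentanoate; 9 5-methylhex-4-enoyl chloride
Product: 12 tert-butyl (2S)-6-(4-methylpent-3-enyl)-4-oxo-2-[4-(triisopropylsilyloxy)phenyl]-2,3-dihydro-4H-pyran-5-carboxylate, via trimethylsilyl ether 10 (not isolated), via C-acylated silyl ether 11 (not isolated)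
Conditions: TMSCl, pyridine, CH2Cl2, 0 °C; MgCl2, then 9, 0 °C to rt; TsOH·H2O, MeOH, rt
Reagents that add atoms: none
Why: Rathke-type C-acylation of the magnesium chelate of the β-keto ester (the transient silyl ether keeps the alcohol from being esterified) followed by acid-catalysed desilylation and cyclodehydration, in which the hydroxyl can only add to the new alkyl ketone because the other carbonyl is a bulky tert-butyl ester, so the chain ends on position 6 and the ester on position 5 without regiochemical ambiguity and the C–O bond of the stereocentre is never broken.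

Step 7
Reactants: 12 tert-butyl (2S)-6-(4-methylpent-3-enyl)-4-oxo-2-[4-(triisopropylsilyloxy)phenyl]-2,3-dihydro-4H-pyran-5-carboxylate
Product: 14 (2S)-6-(4-methylpent-3-enyl)-4-oxo-2-[4-(triisopropylsilyloxy)phenyl]-2,3-dihydro-4H-pyran-5-carboxylic acid, via trimethylsilyl ester 13 (not isolated)
Conditions: TMSOTf, 2,6-lutidine, CH2Cl2, 0 °C; aqueous citric acid work-up
Reagents that add atoms: none
Why: Buffered silyl-triflate cleavage of a tert-butyl ester (loss of isobutene, hydrolysis of the silyl ester on work-up) avoids protic acid that could add to the alkene or ionise the benzylic C2–O1 bond, and the acid is stable to decarboxylation because its α-carbon is sp2.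

Step 8
Reactants: 15 dimethyl methoxymalonate
Product: 16 potassium methyl methoxymalonate
Conditions: KOH (1.0 equiv), MeOH, 0 °C to rt
Reagents that add atoms: potassium hydroxide, [K+].[OH-]
Why: Mono-saponification of a malonic diester stops at the half ester because the carboxylate deactivates the remaining ester.

Step 9
Reactants: 14 (2S)-6-(4-methylpent-3-enyl)-4-oxo-2-[4-(triisopropylsilyloxy)phenyl]-2,3-dihydro-4H-pyran-5-carboxylic acid; 16 potassium methyl methoxymalonate
Product: 19 methyl 2-methoxy-3-[(2S)-6-(4-methylpent-3-enyl)-4-oxo-2-[4-(triisopropylsilyloxy)phenyl]-2,3-dihydro-4H-pyran-5-yl]-3-oxopropanoate, via acyl imidazolide 17 (not isolated), via acylated malonic half acid 18 (not isolated)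
Conditions: CDI, THF, rt; then 16, MgCl2, Et3N, MeCN, rt; 1 M HCl work-up
Reagents that add atoms: none
Why: Decarboxylative Claisen condensation of the Masamune–Brooks type, in which the magnesium enolate of the malonic half ester is C-acylated by the acyl imidazolide and the acylmalonic acid loses CO2, installs the methoxy-bearing β-keto ester under near-neutral conditions that should not enolise C3.

Step 10
Reactants: 19 methyl 2-methoxy-3-[(2S)-6-(4-methylpent-3-enyl)-4-oxo-2-[4-(triisopropylsilyloxy)phenyl]-2,3-dihydro-4H-pyran-5-yl]-3-oxopropanoate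
Product: 21 (2S)-5,7-dihydroxy-6-methoxy-8-(3-methylbut-2-enyl)-2-[4-(triisopropylsilyloxy)phenyl]chroman-4-one, via trione tautomer 20 (not isolated)
Conditions: DBU (2.5 equiv), MeCN, 0 °C to rt; AcOH quench
Reagents that add atoms: none
Why: Proposed new method: DBU first removes C6–H between the C5 ketone and the ester, and this enolate is the resting state; in equilibrium with it is the tautomer with C6 reprotonated and C8 deprotonated, whose dienolate (conjugated through C8a=C4a with both the C4 and the C5 carbonyl) adds through C8 to the neutral ester carbon C7, expels methoxide to give trione 20 and enolises to aromatic ring A. The closest known reactions are the Claisen-type (Dieckmann) cyclisations of polyketo esters to acylphloroglucinols and the base-mediated condensations at the 2-alkyl group of 3-acyl-4-pyranones and 3-acylchromones, but a vinylogous enolate of a 5-acyl dihydropyranone closing onto an ester is not established. Ring A closes in a 6-(enolendo)-exo-trig mode, forming the C7–C8 bond with the carbonyl oxygen outside the new ring. No stereocentre is formed, and C2 stays untouched as long as C3 is not deprotonated. The step needs C8 over C3 deprotonation and C- over O-acylation: C8–H is activated by two carbonyls and C3–H by one, so a weak amine base should reach only C8, the resting keto-ester enolate makes O1 a poor leaving group and so guards ring C against retro-oxa-Michael opening, and O-acylation through the C4 oxygen is reversible whereas C-acylation is fixed by aromatisation. Because ring C holds O1 on C8a, only one regioisomer of the flavanone can form.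

Step 11
Reactants: 21 (2S)-5,7-dihydroxy-6-methoxy-8-(3-methylbut-2-enyl)-2-[4-(triisopropylsilyloxy)phenyl]chroman-4-one
Product: 22 (2S)-5-hydroxy-6,7-dimethoxy-8-(3-methylbut-2-enyl)-2-[4-(triisopropylsilyloxy)phenyl]chroman-4-one
Conditions: TMSCHN2, toluene/MeOH 4:1, 0 °C to rt
Reagents that add atoms: trimethylsilyldiazomethane, C[Si](C)(C)C=[N+]=[N-]
Why: Phenol O-methylation with the diazoalkane should take the acidic, non-chelated 7-hydroxyl para to the carbonyl, while the 5-hydroxyl is held in a hydrogen bond to C4=O and the neutral conditions spare ring C, the prenyl group and the silyl ether.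

Step 12
Reactants: 22 (2S)-5-hydroxy-6,7-dimethoxy-8-(3-methylbut-2-enyl)-2-[4-(triisopropylsilyloxy)phenyl]chroman-4-one
Product: 23 (2S)-5-hydroxy-2-(4-hydroxyphenyl)-6,7-dimethoxy-8-(3-methylbut-2-enyl)chroman-4-one
Conditions: Bu4NF, AcOH (1:1), THF, 0 °C
Reagents that add atoms: none
Why: Fluoride cleaves the aryl silyl ether, and the acetic acid buffer keeps the phenoxide protonated so that the 5-hydroxyflavanone should not open to the chalcone and racemise.

Compound list
1 | 4-hydroxybenzaldehyde | O=Cc1ccc(O)cc1 | starting material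
2 | 4-(triisopropylsilyloxy)benzaldehyde | O=Cc1ccc(O[Si](C(C)C)(C(C)C)C(C)C)cc1 | intermediate
3 | tert-butyl acetoacetate | CC(=O)CC(=O)OC(C)(C)C | starting material
4 | tert-butyl 3-(trimethylsilyloxy)but-2-enoate | CC(O[Si](C)(C)C)=CC(=O)OC(C)(C)C | intermediate
5 | 1-tert-butoxy-1,3-bis(trimethylsilyloxy)buta-1,3-diene | C=C(O[Si](C)(C)C)C=C(OC(C)(C)C)O[Si](C)(C)C | intermediate
6 | tert-butyl (5S)-3,5-bis(trimethylsilyloxy)-5-[4-(triisopropylsilyloxy)phenyl]pent-2-enoate | CC(C)(C)OC(=O)C=C(O[Si](C)(C)C)C[C@H](O[Si](C)(C)C)c1ccc(O[Si](C(C)C)(C(C)C)C(C)C)cc1 | intermediate (not isolated)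
7 | tert-butyl (5S)-5-hydroxy-3-oxo-5-[4-(triisopropylsilyloxy)phenyl]pentanoate | CC(C)(C)OC(=O)CC(=O)C[C@H](O)c1ccc(O[Si](C(C)C)(C(C)C)C(C)C)cc1 | intermediate
8 | 5-methylhex-4-enoic acid | CC(C)=CCCC(=O)O | starting material
9 | 5-methylhex-4-enoyl chloride | CC(C)=CCCC(=O)Cl | intermediate
10 | tert-butyl (5S)-3-oxo-5-[4-(triisopropylsilyloxy)phenyl]-5-(trimethylsilyloxy)pentanoate | CC(C)(C)OC(=O)CC(=O)C[C@H](O[Si](C)(C)C)c1ccc(O[Si](C(C)C)(C(C)C)C(C)C)cc1 | intermediate (not isolated)
11 | tert-butyl (5S)-2-(5-methylhex-4-enoyl)-3-oxo-5-[4-(triisopropylsilyloxy)phenyl]-5-(trimethylsilyloxy)pentanoate (C2 epimers and enol forms) | CC(C)(C)OC(=O)C(C(=O)CCC=C(C)C)C(=O)C[C@H](O[Si](C)(C)C)c1ccc(O[Si](C(C)C)(C(C)C)C(C)C)cc1 | intermediate (not isolated)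
12 | tert-butyl (2S)-6-(4-methylpent-3-enyl)-4-oxo-2-[4-(triisopropylsilyloxy)phenyl]-2,3-dihydro-4H-pyran-5-carboxylate | CC(C)(C)OC(=O)C1=C(CCC=C(C)C)O[C@H](c2ccc(O[Si](C(C)C)(C(C)C)C(C)C)cc2)CC1=O | intermediate
13 | trimethylsilyl (2S)-6-(4-methylpent-3-enyl)-4-oxo-2-[4-(triisopropylsilyloxy)phenyl]-2,3-dihydro-4H-pyran-5-carboxylate | C[Si](C)(C)OC(=O)C1=C(CCC=C(C)C)O[C@H](c2ccc(O[Si](C(C)C)(C(C)C)C(C)C)cc2)CC1=O | intermediate (not isolated)
14 | (2S)-6-(4-methylpent-3-enyl)-4-oxo-2-[4-(triisopropylsilyloxy)phenyl]-2,3-dihydro-4H-pyran-5-carboxylic acid | OC(=O)C1=C(CCC=C(C)C)O[C@H](c2ccc(O[Si](C(C)C)(C(C)C)C(C)C)cc2)CC1=O | intermediate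
15 | dimethyl methoxymalonate | COC(C(=O)OC)C(=O)OC | starting material
16 | potassium methyl methoxymalonate | COC(C(=O)OC)C(=O)[O-].[K+] | intermediate
17 | (2S)-5-(imidazole-1-carbonyl)-6-(4-methylpent-3-enyl)-2-[4-(triisopropylsilyloxy)phenyl]-2,3-dihydro-4H-pyran-4-one | O=C(n1ccnc1)C1=C(CCC=C(C)C)O[C@H](c2ccc(O[Si](C(C)C)(C(C)C)C(C)C)cc2)CC1=O | intermediate (not isolated)
18 | 2-methoxy-2-(methoxycarbonyl)-3-[(2S)-6-(4-methylpent-3-enyl)-4-oxo-2-[4-(triisopropylsilyloxy)phenyl]-2,3-dihydro-4H-pyran-5-yl]-3-oxopropanoic acid (as magnesium carboxylate, either epimer) | COC(=O)C(OC)(C(=O)O)C(=O)C1=C(CCC=C(C)C)O[C@H](c2ccc(O[Si](C(C)C)(C(C)C)C(C)C)cc2)CC1=O | intermediate (not isolated)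
19 | methyl 2-methoxy-3-[(2S)-6-(4-methylpent-3-enyl)-4-oxo-2-[4-(triisopropylsilyloxy)phenyl]-2,3-dihydro-4H-pyran-5-yl]-3-oxopropanoate (either epimer at the methoxy carbon) | COC(=O)C(OC)C(=O)C1=C(CCC=C(C)C)O[C@H](c2ccc(O[Si](C(C)C)(C(C)C)C(C)C)cc2)CC1=O | intermediate (key-step precursor)
20 | (2S)-6-methoxy-8-(3-methylbut-2-enyl)-2-[4-(triisopropylsilyloxy)phenyl]-2,3-dihydro-6H-chromene-4,5,7(8H)-trione | COC1C(=O)C2=C(O[C@H](c3ccc(O[Si](C(C)C)(C(C)C)C(C)C)cc3)CC2=O)C(CC=C(C)C)C1=O | intermediate (not isolated)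
21 | (2S)-5,7-dihydroxy-6-methoxy-8-(3-methylbut-2-enyl)-2-[4-(triisopropylsilyloxy)phenyl]chroman-4-one | COc1c(O)c2c(c(CC=C(C)C)c1O)O[C@H](c1ccc(O[Si](C(C)C)(C(C)C)C(C)C)cc1)CC2=O | intermediate (key-step product)
22 | (2S)-5-hydroxy-6,7-dimethoxy-8-(3-methylbut-2-enyl)-2-[4-(triisopropylsilyloxy)phenyl]chroman-4-one | COc1c(O)c2c(c(CC=C(C)C)c1OC)O[C@H](c1ccc(O[Si](C(C)C)(C(C)C)C(C)C)cc1)CC2=O | intermediate
23 | (2S)-5-hydroxy-2-(4-hydroxyphenyl)-6,7-dimethoxy-8-(3-methylbut-2-enyl)chroman-4-one | COc1c(O)c2c(c(CC=C(C)C)c1OC)O[C@H](c1ccc(O)cc1)CC2=O | target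

Total step count: 12. Longest linear sequence: 9 steps (2, 3, 4, 6, 7, 9, 10, 11, 12).

Steps most likely to fail

Step 10 (carries the label). The keto-ester enolate that DBU forms first may be too unreactive for any ring closure. Slow deprotonation at C3 may open ring C by retro-oxa-Michael elimination and erode the stereocentre, before or after ring A has formed. O-acylation through the C4 oxygen or base-induced loss of the silyl ether may also compete. The fallback uses known chemistry only, sets out from 1 and returns at 23. Commercial 1-(6-hydroxy-2,3,4-trimethoxyphenyl)ethanone F1 is C-prenylated at its only free ring position (NaH, toluene, prenyl bromide; ortho C-alkylation of the sodium phenoxide in a non-polar solvent) to 1-[2-hydroxy-4,5,6-trimethoxy-3-(3-methylbut-2-enyl)phenyl]ethanone F2. Claisen–Schmidt condensation with 1 (KOH, EtOH) gives (E)-1-[2-hydroxy-4,5,6-trimethoxy-3-(3-methylbut-2-enyl)phenyl]-3-(4-hydroxyphenyl)prop-2-en-1-one F3. Its only ortho hydroxyl closes by oxa-Michael addition (NaOAc, EtOH, reflux) to racemic 2-(4-hydroxyphenyl)-5,6,7-trimethoxy-8-(3-methylbut-2-enyl)chroman-4-one F4. MgI2·OEt2 removes only the methyl ether peri to the carbonyl and gives racemic 5-hydroxy-2-(4-hydroxyphenyl)-6,7-dimethoxy-8-(3-methylbut-2-enyl)chroman-4-one F5. Preparative HPLC on a chiral stationary phase then delivers the (2S)-enantiomer 23.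

Step 9. Acyl transfer may be sluggish because the acyl imidazolide is flanked by the C4 carbonyl and the position-6 chain and the methoxy-substituted magnesium enolate is itself hindered. The enolate may also add in conjugate fashion at pyranone position 6. The fallback sets out from 14 and returns at 19. The acid is activated as before (17) and condensed with the unhindered magnesium enolate of methyl hydrogen malonate (potassium methyl malonate, MgCl2, Et3N). The 2-(methoxycarbonyl)-3-[(2S)-6-(4-methylpent-3-enyl)-4-oxo-2-[4-(triisopropylsilyloxy)phenyl]-2,3-dihydro-4H-pyran-5-yl]-3-oxopropanoic acid F6 formed in the flask loses CO2 to methyl 3-[(2S)-6-(4-methylpent-3-enyl)-4-oxo-2-[4-(triisopropylsilyloxy)phenyl]-2,3-dihydro-4H-pyran-5-yl]-3-oxopropanoate F7. Regitz diazo transfer (p-acetamidobenzenesulfonyl azide, Et3N, MeCN) gives methyl 2-diazo-3-[(2S)-6-(4-methylpent-3-enyl)-4-oxo-2-[4-(triisopropylsilyloxy)phenyl]-2,3-dihydro-4H-pyran-5-yl]-3-oxopropanoate F8. Rh2(OAc)4-catalysed O–H insertion of the carbenoid into methanol installs the methoxy group and gives 19.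

Step 4. The electron-rich aldehyde may convert slowly, and facial selectivity may be incomplete or of the opposite sense. The fallback sets out from 3 and 2 and returns at 7. The dianion of 3 (NaH, then n-BuLi, THF, 0 °C) adds through its terminal carbon to 2 at −78 °C (Huckin–Weiler aldol) to give racemic tert-butyl 5-hydroxy-3-oxo-5-[4-(triisopropylsilyloxy)phenyl]pentanoate F9. This is resolved by preparative HPLC on a chiral stationary phase, and the (S)-enantiomer is 7.

Further compounds
F1 | step 10 | 1-(6-hydroxy-2,3,4-trimethoxyphenyl)ethanone | CC(=O)c1c(O)cc(OC)c(OC)c1OC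
F2 | step 10 | 1-[2-hydroxy-4,5,6-trimethoxy-3-(3-methylbut-2-enyl)phenyl]ethanone | CC(=O)c1c(O)c(CC=C(C)C)c(OC)c(OC)c1OC
F3 | step 10 | (E)-1-[2-hydroxy-4,5,6-trimethoxy-3-(3-methylbut-2-enyl)phenyl]-3-(4-hydroxyphenyl)prop-2-en-1-one | O=C(/C=C/c1ccc(O)cc1)c1c(O)c(CC=C(C)C)c(OC)c(OC)c1OC
F4 | step 10 | racemic 2-(4-hydroxyphenyl)-5,6,7-trimethoxy-8-(3-methylbut-2-enyl)chroman-4-one | COc1c(OC)c2c(c(CC=C(C)C)c1OC)OC(c1ccc(O)cc1)CC2=O
F5 | step 10 | racemic 5-hydroxy-2-(4-hydroxyphenyl)-6,7-dimethoxy-8-(3-methylbut-2-enyl)chroman-4-one | COc1c(O)c2c(c(CC=C(C)C)c1OC)OC(c1ccc(O)cc1)CC2=O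
F6 | step 9 | 2-(methoxycarbonyl)-3-[(2S)-6-(4-methylpent-3-enyl)-4-oxo-2-[4-(triisopropylsilyloxy)phenyl]-2,3-dihydro-4H-pyran-5-yl]-3-oxopropanoic acid | COC(=O)C(C(=O)O)C(=O)C1=C(CCC=C(C)C)O[C@H](c2ccc(O[Si](C(C)C)(C(C)C)C(C)C)cc2)CC1=O
F7 | step 9 | methyl 3-[(2S)-6-(4-methylpent-3-enyl)-4-oxo-2-[4-(triisopropylsilyloxy)phenyl]-2,3-dihydro-4H-pyran-5-yl]-3-oxopropanoate | COC(=O)CC(=O)C1=C(CCC=C(C)C)O[C@H](c2ccc(O[Si](C(C)C)(C(C)C)C(C)C)cc2)CC1=O
F8 | step 9 | methyl 2-diazo-3-[(2S)-6-(4-methylpent-3-enyl)-4-oxo-2-[4-(triisopropylsilyloxy)phenyl]-2,3-dihydro-4H-pyran-5-yl]-3-oxopropanoate | COC(=O)C(=[N+]=[N-])C(=O)C1=C(CCC=C(C)C)O[C@H](c2ccc(O[Si](C(C)C)(C(C)C)C(C)C)cc2)CC1=O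
F9 | step 4 | racemic tert-butyl 5-hydroxy-3-oxo-5-[4-(triisopropylsilyloxy)phenyl]pentanoate | CC(C)(C)OC(=O)CC(=O)CC(O)c1ccc(O[Si](C(C)C)(C(C)C)C(C)C)cc1
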